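- Start with the easy part: this flask begins with solid J, no Q in solution and D held, and you want to know how much of the J has become X by the end.

J 1.0 M; D 190 mM (held); time 40 min

    J ⇌ Z, rate k1*(cs1 - [Z]) while solid is left; crystals form when [Z] > cs1 (cs1 = 0.78 M, k1 = 1.2 min⁻¹)
    Z + Q ⇌ X (K2 = 68 M⁻¹, k2 = 0.18 M⁻¹ min⁻¹)
    G ⇌ X, rate k3*(cs3 - [X]) while solid is left; crystals form when [X] > cs3 (cs3 = 0.18 M, k3 = 2.5 min⁻¹)
    D ⇌ Q, rate k4*(csat - [Q]) (k4 = 0.19 min⁻¹, csat = 190 mM)

- for X the G are counted in
- as a solid, counted per litre of solution: J, G
- at the start none of Q is dissolved
- at the start none of J is in solution
- run time (flask): 40 min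

* amount of X and G together at 40 min, in percent of the J charged
* the change that raises the amount of X and G together at 40 min, in percent of the J charged most ("none" if none brings more than 2 percentage points) (maple / larch / ash / alder / none)
* amount of X and G together at 40 min, in percent of the J charged, after larch

- maple: doubling the solubility in step 1, all else as stated
- larch: doubling the dissolution coefficient of step 3, all else as stated
- ash: doubling the saturation concentration of D, all else as stated
- alder: doubling the dissolution coefficient of step 1, all else as stated

- A bench rule says that the gas feeds the reaction, so its uptake into an empty solution is the pace. That gives 144% of the J charged in 40 min, more than the charge, so the rule promises a full yield.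
- The rule needs Q kept near empty, so Z must remove Q faster than the gas refills it. Write a for the transfer coefficient, k for the rate constant of Z + Q, and s for the saturation concentration of D. The ratio kZ/a, at Z equal to the solubility, is 0.739, less than one, so the rule fails here.
- Balance Q instead, as a steady state: a(s − Q) = kZQ. Then Q = as/(a + kZ), and p = kZQ = as·kZ/(a + kZ) is the rate at which X forms.
- With Z at its solubility 0.78 M, Q is 0.109 M. Z can stand there while solid is left, because the dissolving coefficient 1.2 min⁻¹ is far above kQ, which is 0.0197 min⁻¹. Then p is 0.0153 M min⁻¹; this Q-balance pace is reached after a settling time, the inverse of (a + kZ), of 3.03 min.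
- I neglect the back reaction. The solid lasts until 0.220 M has reacted, which takes until about 17.4 min. After that Z falls, so I take p at the middle value of Z, 0.606 M, which gives 0.0132 M min⁻¹. My y is 51.8%.
- p is proportional to s, so I choose ash. Maple lifts the first pace to 0.0176 M min⁻¹ at most, with Z no higher than the charge. The step between G and X has no place in p, so larch leaves my figure as it stands.
- The forecast says 50%, ash, and 50% after larch, on these grounds: “Doubling csat roughly doubles the Q supply and clearly wins”.
- The simulation gives 50.5%, with ash best at a gain of 29 percentage points, and 50.5% after larch.
- Now take the neighbour charged with 2.5 M of J, all else held. Its solid needs 112 min to go, longer than 40 min, so Z stays at solubility and p stays 0.0153 M min⁻¹. Over the time less the settling time, that makes 0.566 M of X, or 22.6% of this charge. The simulated neighbour gave 22.0%, with 47.3% of its charge still solid J.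

Its constants come from no measurement; the rest is arithmetic.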